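The east run, hotter than the north-west run and at half its charge of Q, reads the same top in Z, 27 % of the charge. The east run reads it at 1.33 min, sooner than the north-west run at 2.50 min.

| flask | Q | temperature | remark | time |
|---|---|---|---|---|
| north-west | 0.20 M | 90 °C | the very flask that is asked about, followed so far |  |
| east | 0.10 M | 96 °C | run made earlier |  |
| flask | 0.20 M | 90 °C |  | 4.0 min |

| run | time / min | Z / % |
|---|---|---|
| north-west | 0.200 | 5 |
| north-west | 0.667 | 16 |
| north-west | 1.00 | 23 |
| north-west | 2.00 | 26 |
| north-west | 2.50 | 27 |
| north-west | 3.00 | 23 |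
| east | 0.500 | 18 |
| east | 1.00 | 26 |
| east | 1.33 | 27 |
| east | 2.00 | 24 |
| east | 2.50 | 22 |
| east | 3.00 | 15 |

(readings scatter by 1.5 percentage points)

- dusk: at 4.0 min raise the temperature by 25 K, then wait 8.0 min
- spring: at 4.0 min add Q, 50.0 % of the amount charged, then wait 8.0 min
- winter: change nothing and wait 8.0 min more
- dawn: at 4.0 min take out 90 % of the Z then present, then wait 8.0 min

- a species is counted by the Q in it: one L counts as two
- removed Z is counted in
- what may be going on: Q -> E; E <-> Z; E <-> X; 2 Q -> L; Q <-> J; Z -> G
- additions bring no volume worth counting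

* Z, in percent of the Q first charged, at 4.0 min
* the remedy with the largest gain of Z, or "none" below 2 percentage points (dusk / spring / winter / dawn / none)
* Z present, with what was taken out counted in, in percent of the Q first charged, after spring
* Z present, with what was taken out counted in, in percent of the Q first charged, after winter

Two times are taken for these curves: the time in which Z is supplied and the time in which it is lost. Equal tops suggest that these two moved together, so take them as equal, the symmetric zero of the scale. Both then equal the top time, the time of maximum of an intermediate. With ρ as time over top time, Z is the top height times ρ times e to the power one minus ρ. The east run tests this: at its last reading ρ is 2.26, which gives 17.4 % against 15 % read, with a scatter of 1.5 percentage points.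

The north-west readings put the top time near 2.25 min and the height near 26.5 %. So this flask should hold 21.6 % at 4.0 min. By this reckoning winter reaches 1.85 %. Spring adds a younger curve scaled to the added Q, for 5.51 %. Dawn banks its share of Z, and the gap left behind dies away, for 20.8 %, a change of −0.87 points, below the margin. Dusk is a hotter wait than winter, and I expect no gain from it, so my choice is none.

The forecast gave 19 %, dawn, 5.5 % and 2.5 %: “so the choice is uncertain”. The flask gives 21.6 %, none (dawn −0.57 points), 6.20 % after spring and 2.24 % after winter.

    Q → E (k = 0.0280 s⁻¹, Ea = 93.0 kJ mol⁻¹)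
    E ⇌ Z (K = 6.40, k = 0.990 s⁻¹, Ea = 94.0 kJ mol⁻¹, ΔH = −36.0 kJ mol⁻¹)
    E ⇌ X (K = 3.10, k = 0.500 s⁻¹, Ea = 88.0 kJ mol⁻¹, ΔH = −54.0 kJ mol⁻¹)
    2 Q → L (k = 4.60 × 10⁻⁴ M⁻¹ s⁻¹, Ea = 82.0 kJ mol⁻¹)
    Q ⇌ J (K = 2.20, k = 0.610 s⁻¹, Ea = 91.0 kJ mol⁻¹, ΔH = −19.0 kJ mol⁻¹)
    Z → G (k = 0.0100 s⁻¹, Ea = 93.0 kJ mol⁻¹)
    (constants at 90 °C)

In this flask the half-life of Z by its conversion into G, 1.2 min, is short against 4.0 min. E and Z relax by their own step far faster, with a half-life of 0.606 s. For the neighbouring flask, the same charge read at 1.5 min, the top time gives 24.7 %; the computed value is 24.1 %.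

The runs come from a simulation on assumed constants; the scatter is artificial.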